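**Strategy.** The route rests on building the benzene ring and the five-membered nitrogen ring of the indole skeleton in one cobalt-catalysed [2+2+2] cotrimerization. A tosyl-protected diyne, in which the N1–C2–C3 chain links an N-ethynyl group (future C7a and C7) to a but-3-ynyl group (future C3a and C4), is joined with bis(trimethylsilyl)acetylene, which supplies C5 and C6. The step forms C3a–C7a, C4–C5 and C6–C7 and leaves silicon on the vicinal C5/C6 pair, which ordinary electrophilic substitution of indoles or indolines does not deliver cleanly. Both silyl groups are then exchanged for bromine by ipso substitution, and the bromines at C3 and C2 follow last on the free indole.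

Key step: step 3

Remark: but-3-yn-1-amine is taken as the free base (its hydrochloride would need one more equivalent of Et3N); the target has no stereocentre, so no stereocontrol is required.

**Step 1**
Reactants: 1 but-3-yn-1-amine; 2 4-toluenesulfonyl chloride
Product: 3 N-(but-3-yn-1-yl)-4-methylbenzenesulfonamide
Conditions: Et3N (1.5 equiv), CH2Cl2, 0 °C to rt
Reagents that add atoms: 4-toluenesulfonyl chloride (2), Cc1ccc(cc1)S(=O)(=O)Cl
Why: Sulfonylation of the primary amine (nucleophilic substitution at sulfur, with the amine base taking up HCl) is fast and selective for nitrogen, and the terminal alkyne is inert under these conditions.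

**Step 2**
Reactants: 3 N-(but-3-yn-1-yl)-4-methylbenzenesulfonamide; 4 phenyl[(trimethylsilyl)ethynyl]iodonium trifluoromethanesulfonate
Product: 6 N-(but-3-yn-1-yl)-N-ethynyl-4-methylbenzenesulfonamide, via silylated ynamide 5 (not isolated)
Conditions: KN(SiMe3)2 (1.0 equiv), toluene, 0 °C; 4 (1.2 equiv), 0 °C to rt; then TBAF (1.1 equiv), wet THF, 0 °C
Reagents that add atoms: phenyl[(trimethylsilyl)ethynyl]iodonium trifluoromethanesulfonate (4), C[Si](C)(C)C#C[I+]c1ccccc1.[O-]S(=O)(=O)C(F)(F)F
Why: The sulfonamide N–H is far more acidic than the alkyne C–H, so one equivalent of base gives only the nitrogen anion, which is N-alkynylated by the alkynyliodonium salt (addition at the β-carbon, loss of iodobenzene to an alkylidene carbene, 1,2-shift to the ynamide) without any copper that could couple the free butynyl alkyne, and fluoride then cleaves the labile C(sp)–Si bond of 5 in the same flask (protodesilylation).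

**Step 3**
Reactants: 6 N-(but-3-yn-1-yl)-N-ethynyl-4-methylbenzenesulfonamide; 7 bis(trimethylsilyl)acetylene
Product: 8 1-tosyl-5,6-bis(trimethylsilyl)indoline
Conditions: CpCo(CO)2 (10 mol %), 7 as solvent (large excess), reflux (ca. 135 °C), visible light, 6 added slowly by syringe pump (degassed, in 7/xylene)
Reagents that add atoms: bis(trimethylsilyl)acetylene (7), C[Si](C)(C)C#C[Si](C)(C)C
Why: Light and heat expel CO from CpCo(CO)2 (cyclopentadienylcobalt dicarbonyl) to give a CpCo fragment of monovalent cobalt that binds the two alkynes of 6 and couples them oxidatively to a cobaltacyclopentadiene of trivalent cobalt, which creates C3a–C7a; coordination and insertion of 7 followed by reductive elimination creates C4–C5 and C6–C7 and returns monovalent cobalt. The closest known reaction type is the cobalt-catalysed [2+2+2] cotrimerization of α,ω-diynes with bis(trimethylsilyl)acetylene, together with metal-catalysed [2+2+2] reactions of ynamide-tethered diynes that give indolines. The five-membered ring closes by intramolecular oxidative cyclization of the 1,6-diyne, the three-atom N1–C2–C3 tether holding both alkynes on one metal centre. The benzene ring closes by intermolecular alkyne insertion into the metallacycle and C–C reductive elimination, formally a [4+2] union of the metallacyclic diene with 7. No stereocentre is formed. The step needs cross-cotrimerization instead of self-oligomerization of the diyne, which is secured by the bulk of 7 (it cannot trimerize with itself), its use as solvent and the slow addition of 6, and regiochemistry is not an issue because 7 is symmetric.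

**Step 4**
Reactants: 8 1-tosyl-5,6-bis(trimethylsilyl)indoline
Product: 10 5,6-dibromo-1-tosylindoline, via bromosilyl indoline 9 (not isolated)
Conditions: Br2 (2.5 equiv), pyridine (0.5 equiv), CH2Cl2, 0 °C to rt, dark
Reagents that add atoms: bromine, BrBr
Why: Double electrophilic ipso-bromodesilylation should occur because attack at each silyl-bearing carbon gives a cation stabilized by the β-silicon effect that collapses by loss of Me3SiBr, the first exchange (expected at C5, para to the sulfonamide nitrogen, with relief of strain between the adjacent silyl groups) being faster than the second at C6 (para to the C3 methylene), while the N-tosyl group keeps C4 and C7 unreactive and pyridine buffers any HBr that could cause protodesilylation.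

**Step 5**
Reactants: 10 5,6-dibromo-1-tosylindoline
Product: 11 5,6-dibromoindoline
Conditions: conc. H2SO4, 0 °C to 40 °C; then ice, aq. NaOH
Reagents that add atoms: none
Why: Acidolysis of an N-aryl sulfonamide (N-protonation, S–N heterolysis, hydrolysis of the sulfonyl fragment to the sulfonic acid on quench) is a standard detosylation for aniline-type nitrogen, it leaves the aryl bromides untouched where dissolving-metal or Mg/MeOH conditions would reduce them, and the electron-poor dibrominated ring disfavours migration of the sulfonyl group to carbon.

**Step 6**
Reactants: 11 5,6-dibromoindoline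
Product: 12 5,6-dibromo-1H-indole
Conditions: activated MnO2 (10 equiv), CH2Cl2, rt
Reagents that add atoms: none
Why: Dehydrogenation of a free indoline with manganese dioxide is a standard oxidation driven by aromatization of the pyrrole ring and does not affect aryl bromides.

**Step 7**
Reactants: 12 5,6-dibromo-1H-indole
Product: 14 2,3,5,6-tetrabromo-1H-indole, via 3,5,6-tribromoindole 13 (not isolated)
Conditions: NBS (2.05 equiv), THF, −78 °C to rt, dark
Reagents that add atoms: N-bromosuccinimide, O=C1CCC(=O)N1Br
Why: Electrophilic aromatic bromination of the pyrrole ring should occur first at C3, the most nucleophilic position, and then at C2 of the 3-bromoindole, whereas the benzene ring, already deactivated by two bromines, should not be attacked when only two equivalents are used at low temperature.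

**Compound list**
1 | but-3-yn-1-amine | C#CCCN | starting material
2 | 4-toluenesulfonyl chloride | Cc1ccc(cc1)S(=O)(=O)Cl | starting material
3 | N-(but-3-yn-1-yl)-4-methylbenzenesulfonamide | C#CCCNS(=O)(=O)c1ccc(C)cc1 | intermediate
4 | phenyl[(trimethylsilyl)ethynyl]iodonium trifluoromethanesulfonate | C[Si](C)(C)C#C[I+]c1ccccc1.[O-]S(=O)(=O)C(F)(F)F | starting material
5 | N-(but-3-yn-1-yl)-4-methyl-N-[(trimethylsilyl)ethynyl]benzenesulfonamide | C#CCCN(C#C[Si](C)(C)C)S(=O)(=O)c1ccc(C)cc1 | intermediate (not isolated)
6 | N-(but-3-yn-1-yl)-N-ethynyl-4-methylbenzenesulfonamide | C#CCCN(C#C)S(=O)(=O)c1ccc(C)cc1 | intermediate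
7 | bis(trimethylsilyl)acetylene | C[Si](C)(C)C#C[Si](C)(C)C | starting material
8 | 1-tosyl-5,6-bis(trimethylsilyl)indoline (1-(4-methylbenzenesulfonyl)-5,6-bis(trimethylsilyl)-2,3-dihydro-1H-indole) | Cc1ccc(cc1)S(=O)(=O)N1CCc2cc([Si](C)(C)C)c([Si](C)(C)C)cc21 | intermediate
9 | 5-bromo-1-tosyl-6-(trimethylsilyl)indoline | Cc1ccc(cc1)S(=O)(=O)N1CCc2cc(Br)c([Si](C)(C)C)cc21 | intermediate (not isolated)
10 | 5,6-dibromo-1-tosylindoline | Cc1ccc(cc1)S(=O)(=O)N1CCc2cc(Br)c(Br)cc21 | intermediate
11 | 5,6-dibromoindoline (5,6-dibromo-2,3-dihydro-1H-indole) | Brc1cc2CCNc2cc1Br | intermediate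
12 | 5,6-dibromo-1H-indole | Brc1cc2cc[nH]c2cc1Br | intermediate
13 | 3,5,6-tribromo-1H-indole | Brc1cc2c(Br)c[nH]c2cc1Br | intermediate (not isolated)
14 | 2,3,5,6-tetrabromo-1H-indole | Brc1cc2[nH]c(Br)c(Br)c2cc1Br | target

**Step count.** Total: 7 steps. Longest linear sequence: 7 steps (from but-3-yn-1-amine).

**Steps most likely to fail**

1. Step 3. Self-oligomerization of the diyne may outrun insertion of the hindered silyl alkyne into the cobaltacycle, so that little cross-product forms. The fallback sets out from 6 and changes the placeholder element from silicon to boron. Cotrimerization of 6 with commercial 1,2-bis(pinacolatoboryl)ethyne (CpCo(CO)2, toluene, reflux, light), a flatter alkyne that should insert more readily, should give 1-tosyl-5,6-bis(4,4,5,5-tetramethyl-1,3,2-dioxaborolan-2-yl)indoline F1. Bromodeboronation with CuBr2 (copper dibromide) in MeOH/H2O at 80 °C should then give the dibromide directly. The route is rejoined at 10, and step 4 is bypassed.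

2. Step 5. The S–N cleavage may stay incomplete, or the sulfonyl group may migrate from nitrogen to C7 in the strong acid. The fallback sets out from 10 and reverses the order of deprotection and aromatization. DDQ in refluxing 1,4-dioxane should dehydrogenate the N-sulfonyl indoline to 5,6-dibromo-1-tosyl-1H-indole F2. Its sulfonyl group, now on an indole nitrogen, should be cleaved by NaOH in MeOH/THF/H2O at 60 °C. The route is rejoined at 12, and compound 11 is bypassed.

3. Step 2. The alkylidene carbene may be diverted before its 1,2-shift, or the iodonium salt may decay before N–C bond formation, which would give low conversion in the telescoped sequence. The fallback sets out from 3 and builds the ynamide by N-dichlorovinylation and elimination. Trichloroethene with Cs2CO3 in DMF at 60 °C should give N-(but-3-yn-1-yl)-N-[(E)-1,2-dichloroethenyl]-4-methylbenzenesulfonamide F3. PhLi (3.3 equiv, THF, −78 °C, one equivalent being consumed by the butynyl C–H) should then remove both chlorines by elimination and chlorine–lithium exchange, and a quench with aqueous NH4Cl should deliver the terminal ynamide. The route is rejoined at 6.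

**Further compounds**
F1 | step 3 | 1-tosyl-5,6-bis(4,4,5,5-tetramethyl-1,3,2-dioxaborolan-2-yl)indoline | Cc1ccc(cc1)S(=O)(=O)N1CCc2cc(B3OC(C)(C)C(C)(C)O3)c(B3OC(C)(C)C(C)(C)O3)cc21
F2 | step 5 | 5,6-dibromo-1-tosyl-1H-indole | Cc1ccc(cc1)S(=O)(=O)n1ccc2cc(Br)c(Br)cc21
F3 | step 2 | N-(but-3-yn-1-yl)-N-[(E)-1,2-dichloroethenyl]-4-methylbenzenesulfonamide | C#CCCN(S(=O)(=O)c1ccc(C)cc1)/C(Cl)=C\Cl
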